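**Retrosynthetic overview**
- The (S)-lactol is released last, by neutral enzymatic de-acylation of an (S)-acylal that comes from an acylative dynamic kinetic resolution of the racemic lactol.
- The racemic lactol comes from one Pd-catalysed double carbonylation of a dibromo diaryl ether. The ring-A C–Br, CO and the neighbouring phenol give the seven-membered depsidone lactone; the ring-B C–Br (ortho to CHO), CO and water give the γ-lactol (hydroxyphthalide).
- The dibromo diaryl ether comes from SNAr of a ring-B salicylaldehyde phenol on a ring-A 2-fluorobenzaldehyde, followed by debenzylation.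
- The ring-A fluoride is made from 3,5-difluorotoluene and the ring-B phenol from 2,4-dihydroxybenzaldehyde.
- Ring order: both benzene rings are bought, then the diaryl ether is made, then the depsidone ring and the lactol ring are formed together.

Assumption: the only stereocentre is a lactol carbon that epimerises by ring–chain tautomerism under base, so it is set last and the (S)-lactol is released and handled only under neutral, aprotic conditions, on the premise that it is configurationally stable as isolated.

**Step 1**
Reactants: 1 3,5-difluorotoluene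
Product: 3 2,6-difluoro-4-methylbenzaldehyde, via aryllithium 2 (not isolated)
Conditions: LDA, THF, −78 °C; DMF, −78 °C → rt; aq. HCl
Reagents that add atoms: N,N-dimethylformamide CN(C)C=O
Why: Directed ortho-metalation at the most acidic C–H (between the two fluorines) followed by formylation with DMF.

**Step 2**
Reactants: 3 2,6-difluoro-4-methylbenzaldehyde
Product: 4 2-fluoro-6-methoxy-4-methylbenzaldehyde
Conditions: NaOMe (1.05 equiv), MeOH–THF, 0 °C → rt
Reagents that add atoms: sodium methoxide C[O-].[Na+]
Why: SNAr of one of two equivalent ortho-formyl-activated fluorides; the methoxy group introduced deactivates the ring against a second substitution.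

**Step 3**
Reactants: 4 2-fluoro-6-methoxy-4-methylbenzaldehyde
Product: 5 3-bromo-2-fluoro-6-methoxy-4-methylbenzaldehyde
Conditions: NBS, MeCN, TFA (cat.), rt, dark
Reagents that add atoms: N-bromosuccinimide O=C1CCC(=O)N1Br
Why: Electrophilic aromatic bromination para to the methoxy group (and meta to CHO), the ionic conditions avoiding benzylic bromination.

**Step 4**
Reactants: 6 2,4-dihydroxybenzaldehyde
Product: 7 2,4-bis(benzyloxy)benzaldehyde
Conditions: BnBr (2.3 equiv), K2CO3, DMF, 60 °C
Reagents that add atoms: benzyl bromide BrCc1ccccc1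
Why: Williamson etherification of both phenols.

**Step 5**
Reactants: 7 2,4-bis(benzyloxy)benzaldehyde
Product: 9 2,4-bis(benzyloxy)phenol, via aryl formate 8 (not isolated)
Conditions: mCPBA, CH2Cl2, 0 °C → rt; then Et3N (cat.), MeOH, rt
Reagents that add atoms: 3-chloroperoxybenzoic acid OOC(=O)c1cccc(Cl)c1
Why: Baeyer–Villiger (Dakin-type) oxidation of an electron-rich benzaldehyde with aryl migration, then methanolysis of the aryl formate.

**Step 6**
Reactants: 9 2,4-bis(benzyloxy)phenol
Product: 11 3,5-bis(benzyloxy)-2-hydroxybenzaldehyde, via salicyl alcohol 10 (not isolated)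
Conditions: MgCl2, Et3N, (CH2O)n, MeCN, reflux; aq. HCl
Reagents that add atoms: formaldehyde (as paraformaldehyde) C=O
Why: Magnesium-mediated ortho-formylation of a phenol (Casnati–Skattebøl) at the only free ortho position, the hydroxymethyl intermediate being oxidised by a second formaldehyde.

**Step 7**
Reactants: 11 3,5-bis(benzyloxy)-2-hydroxybenzaldehyde
Product: 12 3,5-bis(benzyloxy)-2-bromo-6-hydroxybenzaldehyde
Conditions: NBS, MeCN, 0 °C
Reagents that add atoms: N-bromosuccinimide O=C1CCC(=O)N1Br
Why: Electrophilic aromatic bromination at the position para to one benzyloxy group and ortho to CHO, the same selectivity as for 3,5-dialkoxybenzaldehydes, rather than the hindered position between the two ethers.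

**Step 8**
Reactants: 5 3-bromo-2-fluoro-6-methoxy-4-methylbenzaldehyde; 12 3,5-bis(benzyloxy)-2-bromo-6-hydroxybenzaldehyde
Product: 13 2-[4,6-bis(benzyloxy)-3-bromo-2-formylphenoxy]-3-bromo-6-methoxy-4-methylbenzaldehyde
Conditions: Cs2CO3, DMSO, 90 °C
Reagents that add atoms: none
Why: SNAr diaryl ether synthesis, the fluoride being activated by the ortho formyl group and the ortho bromine, and the only free phenol of 12 being the nucleophile.

**Step 9**
Reactants: 13 2-[4,6-bis(benzyloxy)-3-bromo-2-formylphenoxy]-3-bromo-6-methoxy-4-methylbenzaldehyde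
Product: 14 3-bromo-2-(3-bromo-2-formyl-4,6-dihydroxyphenoxy)-6-methoxy-4-methylbenzaldehyde
Conditions: BCl3, C6HMe5, CH2Cl2, −78 °C; then H2O
Reagents that add atoms: none
Why: Lewis-acid debenzylation with a cation scavenger at −78 °C, which cleaves aryl benzyl ethers faster than the aryl methyl ether and leaves the aryl bromides and aldehydes intact.

**Step 10**
Reactants: 14 3-bromo-2-(3-bromo-2-formyl-4,6-dihydroxyphenoxy)-6-methoxy-4-methylbenzaldehyde
Product: 17 rac-1,4-dihydroxy-10-methoxy-8-methyl-3,7-dioxo-1,3-dihydro-7H-isobenzofuro[4,5-b][1,4]benzodioxepine-11-carbaldehyde, via bromo depsidone 15 (not isolated), via formyl acid 16 (not isolated)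
Conditions: Pd(OAc)2 (10 mol %), Xantphos (15 mol %), CO (5 bar), Et3N (4 equiv), H2O (3 equiv), 1,4-dioxane, 90 °C; dil. HCl work-up
Reagents that add atoms: carbon monoxide [C-]#[O+]; water O
Why: Proposed new method: Pd(0) inserts into both C–Br bonds and CO insertion gives two acyl-palladium species, of which the ring-A one is captured intramolecularly by the adjacent phenol to close the seven-membered depsidone lactone, while the ring-B one, with no internal nucleophile in reach, is hydrolysed to a 2-formylbenzoic acid that closes at once to the γ-lactol by ring–chain tautomerism (racemic at this stage), so both rings form in one operation; the closest known reaction types are Pd-catalysed intramolecular aryloxycarbonylation (carbonylative lactonisation) and hydroxycarbonylation of 2-bromobenzaldehydes to 3-hydroxyphthalides.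

**Step 11**
Reactants: 17 rac-1,4-dihydroxy-10-methoxy-8-methyl-3,7-dioxo-1,3-dihydro-7H-isobenzofuro[4,5-b][1,4]benzodioxepine-11-carbaldehyde
Product: 18 (1S)-11-formyl-10-methoxy-8-methyl-3,7-dioxo-1,3-dihydro-7H-isobenzofuro[4,5-b][1,4]benzodioxepine-1,4-diyl bis(2-methylpropanoate)
Conditions: (i-PrCO)2O (2.5 equiv), HyperBTM (10 mol %, the enantiomer that gives the (S)-acylal, assigned on the first run by X-ray/ECD), i-Pr2NEt, CH2Cl2, −20 °C
Reagents that add atoms: isobutyric anhydride CC(C)C(=O)OC(=O)C(C)C
Why: Acylative dynamic kinetic resolution under chiral isothiourea (Lewis-base) catalysis, in which the amine base interconverts the lactol enantiomers through the open formyl carboxylate while the chiral acyl-isothiouronium acylates one of them faster, fixing C1 as the configurationally stable (S)-acylal; the phenol is esterified as well, without stereochemical consequence.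

**Step 12**
Reactants: 18 (1S)-11-formyl-10-methoxy-8-methyl-3,7-dioxo-1,3-dihydro-7H-isobenzofuro[4,5-b][1,4]benzodioxepine-1,4-diyl bis(2-methylpropanoate)
Product: 19 (1S)-1,4-dihydroxy-10-methoxy-8-methyl-3,7-dioxo-1,3-dihydro-7H-isobenzofuro[4,5-b][1,4]benzodioxepine-11-carbaldehyde
Conditions: Novozym 435 (immobilised CAL-B), n-BuOH (10 equiv), MTBE, 30 °C; filter, evaporate cold, crystallise from a non-basic solvent
Reagents that add atoms: none
Why: Lipase-catalysed alcoholysis (transesterification) removes the acylal and aryl esters by acyl–oxygen cleavage under neutral, base-free conditions, so the C1–O bond is never broken and the (S) configuration is retained.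

**Compound list**
1 | 3,5-difluorotoluene | Cc1cc(F)cc(F)c1 | starting material
2 | (2,6-difluoro-4-methylphenyl)lithium | [Li]c1c(F)cc(C)cc1F | intermediate
3 | 2,6-difluoro-4-methylbenzaldehyde | Cc1cc(F)c(C=O)c(F)c1 | intermediate
4 | 2-fluoro-6-methoxy-4-methylbenzaldehyde | COc1cc(C)cc(F)c1C=O | intermediate
5 | 3-bromo-2-fluoro-6-methoxy-4-methylbenzaldehyde | COc1cc(C)c(Br)c(F)c1C=O | intermediate
6 | 2,4-dihydroxybenzaldehyde | O=Cc1ccc(O)cc1O | starting material
7 | 2,4-bis(benzyloxy)benzaldehyde | O=Cc1ccc(OCc2ccccc2)cc1OCc1ccccc1 | intermediate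
8 | 2,4-bis(benzyloxy)phenyl formate | O=COc1ccc(OCc2ccccc2)cc1OCc1ccccc1 | intermediate
9 | 2,4-bis(benzyloxy)phenol | Oc1ccc(OCc2ccccc2)cc1OCc1ccccc1 | intermediate
10 | 2,4-bis(benzyloxy)-6-(hydroxymethyl)phenol | OCc1cc(OCc2ccccc2)cc(OCc2ccccc2)c1O | intermediate
11 | 3,5-bis(benzyloxy)-2-hydroxybenzaldehyde | O=Cc1cc(OCc2ccccc2)cc(OCc2ccccc2)c1O | intermediate
12 | 3,5-bis(benzyloxy)-2-bromo-6-hydroxybenzaldehyde | O=Cc1c(Br)c(OCc2ccccc2)cc(OCc2ccccc2)c1O | intermediate
13 | 2-[4,6-bis(benzyloxy)-3-bromo-2-formylphenoxy]-3-bromo-6-methoxy-4-methylbenzaldehyde | COc1cc(C)c(Br)c(Oc2c(OCc3ccccc3)cc(OCc3ccccc3)c(Br)c2C=O)c1C=O | intermediate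
14 | 3-bromo-2-(3-bromo-2-formyl-4,6-dihydroxyphenoxy)-6-methoxy-4-methylbenzaldehyde | COc1cc(C)c(Br)c(Oc2c(O)cc(O)c(Br)c2C=O)c1C=O | intermediate
15 | 7-bromo-8-hydroxy-3-methoxy-1-methyl-11-oxo-11H-dibenzo[b,e][1,4]dioxepine-4,6-dicarbaldehyde | COc1cc(C)c2c(c1C=O)Oc1c(cc(O)c(Br)c1C=O)OC2=O | intermediate
16 | 4,6-diformyl-8-hydroxy-3-methoxy-1-methyl-11-oxo-11H-dibenzo[b,e][1,4]dioxepine-7-carboxylic acid | COc1cc(C)c2c(c1C=O)Oc1c(cc(O)c(C(=O)O)c1C=O)OC2=O | intermediate
17 | rac-1,4-dihydroxy-10-methoxy-8-methyl-3,7-dioxo-1,3-dihydro-7H-isobenzofuro[4,5-b][1,4]benzodioxepine-11-carbaldehyde (racemic lactol) | COc1cc(C)c2c(c1C=O)Oc1c(cc(O)c3c1C(O)OC3=O)OC2=O | intermediate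
18 | (1S)-11-formyl-10-methoxy-8-methyl-3,7-dioxo-1,3-dihydro-7H-isobenzofuro[4,5-b][1,4]benzodioxepine-1,4-diyl bis(2-methylpropanoate) | COc1cc(C)c2c(c1C=O)Oc1c(cc(OC(=O)C(C)C)c3c1[C@@H](OC(=O)C(C)C)OC3=O)OC2=O | intermediate
19 | (1S)-1,4-dihydroxy-10-methoxy-8-methyl-3,7-dioxo-1,3-dihydro-7H-isobenzofuro[4,5-b][1,4]benzodioxepine-11-carbaldehyde | COc1cc(C)c2c(c1C=O)Oc1c(cc(O)c3c1[C@@H](O)OC3=O)OC2=O | target

**Step count**
Total: 12 steps. Longest linear sequence: 9 steps (6 → 19, steps 4–12); the ring-A branch (steps 1–3) joins at step 8.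

**Three steps most likely to fail**

Step 10 (double carbonylation). Water may intercept the ring-A acyl-palladium before the phenol does, and the di-ortho-substituted bromide may insert slowly. The fallback sets out from 14. Both bromides are hydroxycarbonylated with excess water (Pd(OAc)2/Xantphos, CO, K2CO3, dioxane–H2O). This gives the seco acid rac-3-formyl-4-methoxy-6-methyl-2-[(3,5,7-trihydroxy-1-oxo-1,3-dihydro-2-benzofuran-4-yl)oxy]benzoic acid F2, in which the lactol is already closed. The seven-membered lactone is then closed separately by classical dehydrative lactonisation (TFAA, toluene, then aqueous NaHCO3 to cleave trifluoroacetates). The fallback comes back to the route at 17.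

Step 8 (SNAr). The ether is flanked by four ortho substituents, and the fluoride is hindered by the neighbouring bromine. The fallback sets out from 4 and 11, the two fragments before bromination. The same Cs2CO3/DMSO coupling on this less hindered pair gives 2-[2,4-bis(benzyloxy)-6-formylphenoxy]-6-methoxy-4-methylbenzaldehyde F1. Both bromines are then introduced late with NBS (2.1 equiv, MeCN): on ring B para to a benzyloxy group and on ring A para to the methoxy group. The ring-A regiochemistry (para to OMe versus para to OAr) is less secure here and an isomer may need to be separated. The fallback comes back to the route at 13.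

Step 11 (acylative DKR). The enantioselectivity on this bulky lactol is unknown, and an uncatalysed acylation through the open formyl carboxylate could erode it. The fallback sets out from 17 and also removes the need for step 12. Acid-catalysed pseudo-ester formation with (S)-1-(2-nitrophenyl)ethanol (PPTS, toluene, 4 Å sieves, 60 °C) gives two diastereomeric acetals. The phenol stays free. The diastereomer (1S)-4-hydroxy-10-methoxy-8-methyl-1-[(1S)-1-(2-nitrophenyl)ethoxy]-3,7-dioxo-1,3-dihydro-7H-isobenzofuro[4,5-b][1,4]benzodioxepine-11-carbaldehyde F3 is isolated by chromatography or crystallisation. The other diastereomer is re-equilibrated with acid and recycled. Photolysis (365 nm, MeCN, rt, neutral) then cleaves the o-nitrobenzylic C–O bond only, so C1 keeps its configuration. The fallback comes back to the route at 19.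

**Further compounds**
F1 | step 8 | 2-[2,4-bis(benzyloxy)-6-formylphenoxy]-6-methoxy-4-methylbenzaldehyde | COc1cc(C)cc(Oc2c(OCc3ccccc3)cc(OCc3ccccc3)cc2C=O)c1C=O
F2 | step 10 | rac-3-formyl-4-methoxy-6-methyl-2-[(3,5,7-trihydroxy-1-oxo-1,3-dihydro-2-benzofuran-4-yl)oxy]benzoic acid | COc1cc(C)c(C(=O)O)c(Oc2c(O)cc(O)c3c2C(O)OC3=O)c1C=O
F3 | step 11 | (1S)-4-hydroxy-10-methoxy-8-methyl-1-[(1S)-1-(2-nitrophenyl)ethoxy]-3,7-dioxo-1,3-dihydro-7H-isobenzofuro[4,5-b][1,4]benzodioxepine-11-carbaldehyde | COc1cc(C)c2c(c1C=O)Oc1c(cc(O)c3c1[C@@H](O[C@@H](C)c1ccccc1[N+](=O)[O-])OC3=O)OC2=O
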